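**Plan**

- Numbering: spiro[4.5]dec-7-ene. C1 bears the side chain C1'–C6', C4 bears a methyl group, C5 is the spiro atom, C7=C8 carries the C8 methyl group, and C9 is the carbinol carbon.
- Enabling feature: ring C5–C10 is a trans-carveol whose C5 hydrogen is replaced by C1, on the face that also holds the C9 oxygen. (R)-Carvone 1 has C5 in this sense, so a configuration-retaining carbenoid insertion into C5–H can make C1–C5.
- Cuts, last-made first: acetate C–O; C2'–C3' (B-alkyl cross-coupling with a vinyl iodide made from hydroxy ester 2); C1'=C2' and C1'–CH3 (ester into isopropenyl); C2–O; C1–C5 (insertion); C1–C2 (Claisen condensation); C3=C4 (olefination after cleavage of the isopropenyl group of 1).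
- Forward order: the cyclohexene is present from the start, the tether C4–C3–C2–C1 is grown on C5, the cyclopentane closes as the spiro ring in the insertion, and the side chain is joined afterwards.
- Stereochemistry: C5 comes from 1. C9 is set by 1,2-reduction and Mitsunobu inversion, and C4 by a ligand-controlled copper hydride reduction. C1 is set by ruthenium–BINAP hydrogenation of the β-keto ester under dynamic kinetic resolution. C1' is set by hydroboration away from quaternary C5, and C5' comes from 2.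

Key step: step 13

Assumption: the copper hydride complex of (S)-p-Tol-BINAP is taken to add hydride to the Si face of C4 in the (E)-enoate of step 10; the antipodal ligand is equally available should a model reduction show the opposite sense. (TBS = tert-butyldimethylsilyl.)

**Step 1**
Reactants: 2 methyl (2R)-3-hydroxy-2-methylpropanoate
Product: 3 methyl (2R)-3-(TBS-oxy)-2-methylpropanoate
Conditions: TBSCl, imidazole, CH2Cl2, 0 °C to rt
Reagents that add atoms: tert-butyldimethylsilyl chloride, CC(C)(C)[Si](C)(C)Cl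
Why: Imidazole-promoted silyl ether formation on a primary alcohol, which leaves the future C5' stereocentre untouched.

**Step 2**
Reactants: 3 methyl (2R)-3-(TBS-oxy)-2-methylpropanoate
Product: 4 (2R)-3-(TBS-oxy)-2-methylpropanal
Conditions: i-Bu2AlH, CH2Cl2, −78 °C; aqueous work-up
Reagents that add atoms: none
Why: Partial ester reduction, in which the aluminium hemiacetal persists at low temperature and releases the aldehyde only on work-up, so that C5' should not epimerise.

**Step 3**
Reactants: 4 (2R)-3-(TBS-oxy)-2-methylpropanal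
Product: 5 tert-butyl{[(2S,3E)-4-iodo-2-methylbut-3-en-1-yl]oxy}dimethylsilane
Conditions: CrCl2, CHI3, THF, 0 °C to rt
Reagents that add atoms: iodoform, IC(I)I
Why: Takai olefination, in which the geminal dichromium species adds to the aldehyde and eliminates to the (E)-vinyl iodide under non-basic conditions, adding C3' and keeping the α-stereocentre.

**Step 4**
Reactants: 1 (R)-carvone
Product: 6 (1R,5R)-2-methyl-5-(prop-1-en-2-yl)cyclohex-2-en-1-ol (cis-carveol)
Conditions: NaBH4, CeCl3·7H2O, MeOH, 0 °C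
Reagents that add atoms: none
Why: Luche reduction, in which the hard cerium-modified borohydride attacks only the carbonyl carbon C9 and does so axially, giving the pseudo-equatorial alcohol cis to the isopropenyl group.

**Step 5**
Reactants: 6 cis-carveol
Product: 7 (1S,5R)-2-methyl-5-(prop-1-en-2-yl)cyclohex-2-en-1-yl 4-nitrobenzoate
Conditions: 4-O2NC6H4CO2H, PPh3, DIAD, THF, 0 °C to rt
Reagents that add atoms: 4-nitrobenzoic acid, OC(=O)c1ccc(cc1)[N+](=O)[O-]
Why: Mitsunobu reaction, in which SN2 displacement of the oxyphosphonium ion by the acidic carboxylate inverts C9 to the S configuration of the target.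

**Step 6**
Reactants: 7 trans-carveyl 4-nitrobenzoate
Product: 8 (1S,5R)-2-methyl-5-(prop-1-en-2-yl)cyclohex-2-en-1-ol (trans-carveol)
Conditions: K2CO3 (cat.), MeOH, rt
Reagents that add atoms: none
Why: Base-catalysed methanolysis cleaves the electron-poor benzoate at the acyl carbon, so the C9–O bond and its configuration are kept.

**Step 7**
Reactants: 8 trans-carveol
Product: 9 tert-butyldimethyl{[(1S,5R)-2-methyl-5-(prop-1-en-2-yl)cyclohex-2-en-1-yl]oxy}silane
Conditions: TBSCl, imidazole, DMF, rt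
Reagents that add atoms: tert-butyldimethylsilyl chloride, CC(C)(C)[Si](C)(C)Cl
Why: Silyl ether formation gives a C9 protecting group that should tolerate enolates, carbenoids, radicals, Grignard reagents and boranes.

**Step 8**
Reactants: 9 trans-carveol TBS ether
Product: 11 1-[(1R,5S)-5-(TBS-oxy)-4-methylcyclohex-3-en-1-yl]ethan-1-one, via vicinal diol 10 (not isolated)
Conditions: OsO4 (cat.), NaIO4, 2,6-lutidine, dioxane–H2O, rt
Reagents that add atoms: osmium tetroxide (oxygen carrier), O=[Os](=O)(=O)=O; sodium periodate, [Na+].[O-]I(=O)(=O)=O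
Why: Lemieux–Johnson oxidation, in which OsO4 should take the open 1,1-disubstituted alkene before the trisubstituted ring alkene (shielded and inductively deactivated by the silyloxy group), NaIO4 cleaves diol 10, and the lutidine buffer protects C5 from epimerisation.

**Step 9**
Reactants: 11 methyl ketone; 12 trimethyl phosphonoacetate
Product: 13 methyl (2E)-3-[(1R,5S)-5-(TBS-oxy)-4-methylcyclohex-3-en-1-yl]but-2-enoate
Conditions: NaH, THF, 0 to 50 °C
Reagents that add atoms: none
Why: Horner–Wadsworth–Emmons olefination of a methyl ketone, in which the branched ring substituent settles trans to the ester so the (E)-enoate should dominate, the (Z)-isomer being removed by chromatography.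

**Step 10**
Reactants: 13 (E)-enoate
Product: 14 methyl (3S)-3-[(1R,5S)-5-(TBS-oxy)-4-methylcyclohex-3-en-1-yl]butanoate
Conditions: CuCl, NaOt-Bu, (S)-p-Tol-BINAP (all cat.), (EtO)2MeSiH, t-BuOH, toluene, 0 °C to rt
Reagents that add atoms: none
Why: Ligand-controlled copper hydride conjugate reduction (asymmetric 1,4-hydrosilylation) of a β,β-disubstituted enoate, which delivers hydride to the Si face of C4 and sets 4S while the isolated ring alkene is inert.

**Step 11**
Reactants: 14 saturated ester; 15 methyl acetate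
Product: 16 methyl (5S)-5-[(1R,5S)-5-(TBS-oxy)-4-methylcyclohex-3-en-1-yl]-3-oxohexanoate
Conditions: LiN(i-Pr)2, THF, −78 to −10 °C; aq. NH4Cl
Reagents that add atoms: none
Why: Crossed Claisen condensation, in which excess lithium enolate of 15 acylates at the unhindered ester of 14 and the product rests as its enolate until the quench, bringing in C1 and C1'.

**Step 12**
Reactants: 16 β-keto ester
Product: 17 methyl (5S)-2-diazo-5-[(1R,5S)-5-(TBS-oxy)-4-methylcyclohex-3-en-1-yl]-3-oxohexanoate
Conditions: 4-AcNHC6H4SO2N3, Et3N, MeCN, rt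
Reagents that add atoms: 4-acetamidobenzenesulfonyl azide, CC(=O)Nc1ccc(cc1)S(=O)(=O)N=[N+]=[N-]
Why: Regitz diazo transfer to the doubly activated methylene group C1, a routine reaction of β-keto esters.

**Step 13**
Reactants: 17 α-diazo-β-keto ester
Product: 18 methyl (1R,4S,5S,9S)-9-(TBS-oxy)-4,8-dimethyl-2-oxospiro[4.5]dec-7-ene-1-carboxylate (C1 enolisable, drawn as 1R)
Conditions: Rh2(OAc)4 (1 mol %), CH2Cl2, slow addition of 17, rt to 40 °C
Reagents that add atoms: none
Why: Rh2(OAc)4 expels N2 from 17 and leaves an electrophilic rhodium carbenoid at C1, which takes up the C5–H bond in a single concerted three-centre event: hydrogen passes to C1 as C1–C5 forms and the catalyst departs. The closest known reaction type is the dirhodium tetracarboxylate-catalysed intramolecular 1,5 C–H insertion of α-diazo-β-keto esters into tertiary C–H bonds, which gives 2-oxocyclopentanecarboxylates. The cyclopentane C1–C5 closes in the 1,5 mode through a six-membered array (C1, C2, C3, C4, C5, H), and because C5 is already a ring atom the new ring is spiro to the cyclohexene. C5 becomes quaternary with retention, so carvone controls it, whereas C1 is born enolisable and is fixed only in step 14. Selectivity is needed against the C4 methyl group (the only other 1,5 site, but primary and least hydridic), against C6–H and C10–H (six-membered ring closure) and against C7=C8 (a seven-atom tether), so the tertiary C5–H should win on electronics and ring size. The silyl ether on the face of C5–H can be avoided by reaction through the half-chair with the tether axial and C5–H equatorial.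

**Step 14**
Reactants: 18 spiro β-keto ester
Product: 19 methyl (1R,2R,4S,5S,9S)-9-(TBS-oxy)-2-hydroxy-4,8-dimethylspiro[4.5]dec-7-ene-1-carboxylate
Conditions: [RuCl(C6H6)((R)-BINAP)]Cl (1 mol %), H2 (100 atm), CH2Cl2, 50 °C
Reagents that add atoms: none
Why: Noyori asymmetric hydrogenation with dynamic kinetic resolution, the standard reaction of 2-oxocycloalkanecarboxylates, in which C1 epimerises through the enol faster than the chelated ketone is reduced, (R)-BINAP sets 2R and the ring enforces the anti hydroxy ester, so that the ester is locked on the C6 face of the cyclopentane, trans to the C4 methyl group, while the non-coordinating ring alkene is left alone.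

**Step 15**
Reactants: 19 hydroxy ester
Product: 20 methyl (1R,2R,4S,5S,9S)-9-(TBS-oxy)-4,8-dimethyl-2-[(phenoxycarbonothioyl)oxy]spiro[4.5]dec-7-ene-1-carboxylate
Conditions: PhOC(S)Cl, pyridine, DMAP (cat.), CH2Cl2, 0 °C to rt
Reagents that add atoms: O-phenyl chlorothionoformate, ClC(=S)Oc1ccccc1
Why: Acylation of the unhindered C2 alcohol under weak base gives the thionocarbonate needed for a Barton–McCombie deoxygenation without β-elimination or epimerisation at C1.

**Step 16**
Reactants: 20 thionocarbonate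
Product: 21 methyl (1S,4S,5S,9S)-9-(TBS-oxy)-4,8-dimethylspiro[4.5]dec-7-ene-1-carboxylate
Conditions: Bu3SnH, AIBN (cat.), toluene, 85 °C
Reagents that add atoms: none
Why: Barton–McCombie deoxygenation, in which the stannyl radical adds to C=S, C2–O fragments, and the secondary C2 radical is quenched by concentrated Bu3SnH before it can reach C7=C8, the neutral medium keeping C1 intact.

**Step 17**
Reactants: 21 spiro ester
Product: 23 1-[(1S,4S,5S,9S)-9-(TBS-oxy)-4,8-dimethylspiro[4.5]dec-7-en-1-yl]ethan-1-one, via Weinreb amide 22 (not isolated)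
Conditions: MeNH(OMe)·HCl, i-PrMgCl, THF, −15 to 0 °C; then MeMgBr, 0 °C to rt; aq. NH4Cl
Reagents that add atoms: N,O-dimethylhydroxylamine hydrochloride (atoms stay only in 22), CNOC.Cl; methylmagnesium bromide, C[Mg]Br
Why: Weinreb ketone synthesis in one flask, in which the chelated tetrahedral adduct of 22 and MeMgBr survives until the quench, so that only one methyl group is added and the free ketone never meets base.

**Step 18**
Reactants: 23 methyl ketone
Product: 24 tert-butyl{[(1R,4S,5S,9S)-4,8-dimethyl-1-(prop-1-en-2-yl)spiro[4.5]dec-7-en-9-yl]oxy}dimethylsilane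
Conditions: Cp2TiMe2, toluene, 75 °C, dark
Reagents that add atoms: dimethyltitanocene, C[Ti](C)(C1C=CC=C1)C1C=CC=C1
Why: Petasis methylenation, whose non-basic titanium methylidene converts hindered enolisable ketones into 1,1-disubstituted alkenes without epimerising the α-carbon C1.

**Step 19**
Reactants: 24 isopropenyl spirocycle; 5 vinyl iodide
Product: 26 (1R,4S,5S,9S)-9-(TBS-oxy)-1-[(2R,4E,6S)-7-(TBS-oxy)-6-methylhept-4-en-2-yl]-4,8-dimethylspiro[4.5]dec-7-ene, via B-alkyl-9-BBN borane 25 (not isolated)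
Conditions: 9-BBN-H, THF, rt; then 5, PdCl2(dppf) (cat.), AsPh3 (cat.), Cs2CO3, DMF–H2O, rt to 45 °C
Reagents that add atoms: 9-borabicyclo[3.3.1]nonane (boron stays only in 25), B1C2CCCC1CCC2
Why: Hydroboration followed by B-alkyl Suzuki–Miyaura coupling, in which 9-BBN-H takes only the 1,1-disubstituted alkene, in the rotamer with =CH2 eclipsing C1–H and from the face turned away from quaternary C5, which sets 1'R (the sense known for 20-methylenepregnanes, whose C17/C20 pair has the same relative configuration), and primary borane 25 then couples with 5.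

**Step 20**
Reactants: 26 coupled diene
Product: 27 (1R,4S,5S,9S)-9-(TBS-oxy)-1-[(2R,6S)-7-(TBS-oxy)-6-methylheptan-2-yl]-4,8-dimethylspiro[4.5]dec-7-ene
Conditions: TsNHNH2, NaOAc, DME–H2O, reflux
Reagents that add atoms: none
Why: Diimide reduction, whose concerted syn hydrogen transfer is far faster to the 1,2-disubstituted C3'=C4' alkene than to the hindered trisubstituted C7=C8.

**Step 21**
Reactants: 27 bis-silyl ether
Product: 28 (2S,6R)-6-[(1R,4S,5S,9S)-9-hydroxy-4,8-dimethylspiro[4.5]dec-7-en-1-yl]-2-methylheptan-1-ol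
Conditions: Bu4NF, THF, rt to 45 °C
Reagents that add atoms: none
Why: Fluoride-induced desilylation removes both silyl ethers without touching any stereocentre.

**Step 22**
Reactants: 28 diol
Product: 29 (2S,6R)-6-[(1R,4S,5S,9S)-9-hydroxy-4,8-dimethylspiro[4.5]dec-7-en-1-yl]-2-methylheptyl acetate (target)
Conditions: AcCl (1.05 equiv), 2,4,6-collidine, CH2Cl2, −78 °C
Reagents that add atoms: acetyl chloride, CC(=O)Cl
Why: Chemoselective acylation, in which at low temperature with a hindered weak base the primary C6' hydroxyl should react well before the secondary allylic C9 hydroxyl flanked by the C8 methyl group and the spiro centre.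

**Compound list**

1 | (R)-carvone | CC1=CC[C@H](CC1=O)C(C)=C | starting material
2 | methyl (2R)-3-hydroxy-2-methylpropanoate | COC(=O)[C@H](C)CO | starting material
3 | methyl (2R)-3-(TBS-oxy)-2-methylpropanoate | COC(=O)[C@H](C)CO[Si](C)(C)C(C)(C)C | intermediate
4 | (2R)-3-(TBS-oxy)-2-methylpropanal | O=C[C@H](C)CO[Si](C)(C)C(C)(C)C | intermediate
5 | tert-butyl{[(2S,3E)-4-iodo-2-methylbut-3-en-1-yl]oxy}dimethylsilane | I/C=C/[C@H](C)CO[Si](C)(C)C(C)(C)C | intermediate
6 | (1R,5R)-cis-carveol | CC(=C)[C@@H]1CC=C(C)[C@H](O)C1 | intermediate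
7 | (1S,5R)-trans-carveyl 4-nitrobenzoate | CC(=C)[C@@H]1CC=C(C)[C@@H](OC(=O)c2ccc(cc2)[N+](=O)[O-])C1 | intermediate
8 | (1S,5R)-trans-carveol | CC(=C)[C@@H]1CC=C(C)[C@@H](O)C1 | intermediate
9 | trans-carveol TBS ether | CC(=C)[C@@H]1CC=C(C)[C@@H](O[Si](C)(C)C(C)(C)C)C1 | intermediate
10 | 2-[(1R,5S)-5-(TBS-oxy)-4-methylcyclohex-3-en-1-yl]propane-1,2-diol (both carbinol epimers) | CC(O)(CO)[C@@H]1CC=C(C)[C@@H](O[Si](C)(C)C(C)(C)C)C1 | intermediate
11 | 1-[(1R,5S)-5-(TBS-oxy)-4-methylcyclohex-3-en-1-yl]ethan-1-one | CC(=O)[C@@H]1CC=C(C)[C@@H](O[Si](C)(C)C(C)(C)C)C1 | intermediate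
12 | trimethyl phosphonoacetate | COC(=O)CP(=O)(OC)OC | starting material
13 | methyl (2E)-3-[(1R,5S)-5-(TBS-oxy)-4-methylcyclohex-3-en-1-yl]but-2-enoate | COC(=O)/C=C(\C)[C@@H]1CC=C(C)[C@@H](O[Si](C)(C)C(C)(C)C)C1 | intermediate
14 | methyl (3S)-3-[(1R,5S)-5-(TBS-oxy)-4-methylcyclohex-3-en-1-yl]butanoate | COC(=O)C[C@H](C)[C@@H]1CC=C(C)[C@@H](O[Si](C)(C)C(C)(C)C)C1 | intermediate
15 | methyl acetate | COC(C)=O | starting material
16 | methyl (5S)-5-[(1R,5S)-5-(TBS-oxy)-4-methylcyclohex-3-en-1-yl]-3-oxohexanoate | COC(=O)CC(=O)C[C@H](C)[C@@H]1CC=C(C)[C@@H](O[Si](C)(C)C(C)(C)C)C1 | intermediate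
17 | methyl (5S)-2-diazo-5-[(1R,5S)-5-(TBS-oxy)-4-methylcyclohex-3-en-1-yl]-3-oxohexanoate | COC(=O)C(=[N+]=[N-])C(=O)C[C@H](C)[C@@H]1CC=C(C)[C@@H](O[Si](C)(C)C(C)(C)C)C1 | intermediate
18 | methyl (1R,4S,5S,9S)-9-(TBS-oxy)-4,8-dimethyl-2-oxospiro[4.5]dec-7-ene-1-carboxylate | COC(=O)[C@H]1C(=O)C[C@H](C)[C@@]12CC=C(C)[C@@H](O[Si](C)(C)C(C)(C)C)C2 | intermediate
19 | methyl (1R,2R,4S,5S,9S)-9-(TBS-oxy)-2-hydroxy-4,8-dimethylspiro[4.5]dec-7-ene-1-carboxylate | COC(=O)[C@H]1[C@H](O)C[C@H](C)[C@@]12CC=C(C)[C@@H](O[Si](C)(C)C(C)(C)C)C2 | intermediate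
20 | O-phenyl thionocarbonate of 19 | COC(=O)[C@H]1[C@H](OC(=S)Oc3ccccc3)C[C@H](C)[C@@]12CC=C(C)[C@@H](O[Si](C)(C)C(C)(C)C)C2 | intermediate
21 | methyl (1S,4S,5S,9S)-9-(TBS-oxy)-4,8-dimethylspiro[4.5]dec-7-ene-1-carboxylate | COC(=O)[C@H]1CC[C@H](C)[C@@]12CC=C(C)[C@@H](O[Si](C)(C)C(C)(C)C)C2 | intermediate
22 | (1S,4S,5S,9S)-9-(TBS-oxy)-N-methoxy-N,4,8-trimethylspiro[4.5]dec-7-ene-1-carboxamide | CON(C)C(=O)[C@H]1CC[C@H](C)[C@@]12CC=C(C)[C@@H](O[Si](C)(C)C(C)(C)C)C2 | intermediate
23 | 1-[(1S,4S,5S,9S)-9-(TBS-oxy)-4,8-dimethylspiro[4.5]dec-7-en-1-yl]ethan-1-one | CC(=O)[C@H]1CC[C@H](C)[C@@]12CC=C(C)[C@@H](O[Si](C)(C)C(C)(C)C)C2 | intermediate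
24 | tert-butyl{[(1R,4S,5S,9S)-4,8-dimethyl-1-(prop-1-en-2-yl)spiro[4.5]dec-7-en-9-yl]oxy}dimethylsilane | CC(=C)[C@H]1CC[C@H](C)[C@@]12CC=C(C)[C@@H](O[Si](C)(C)C(C)(C)C)C2 | intermediate
25 | 9-{(2R)-2-[(1R,4S,5S,9S)-9-(TBS-oxy)-4,8-dimethylspiro[4.5]dec-7-en-1-yl]propyl}-9-borabicyclo[3.3.1]nonane | C[C@H](CB1C2CCCC1CCC2)[C@H]3CC[C@H](C)[C@@]34CC=C(C)[C@@H](O[Si](C)(C)C(C)(C)C)C4 | intermediate
26 | (1R,4S,5S,9S)-9-(TBS-oxy)-1-[(2R,4E,6S)-7-(TBS-oxy)-6-methylhept-4-en-2-yl]-4,8-dimethylspiro[4.5]dec-7-ene | CC(C)(C)[Si](C)(C)OC[C@@H](C)/C=C/C[C@@H](C)[C@H]1CC[C@H](C)[C@@]12CC=C(C)[C@@H](O[Si](C)(C)C(C)(C)C)C2 | intermediate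
27 | (1R,4S,5S,9S)-9-(TBS-oxy)-1-[(2R,6S)-7-(TBS-oxy)-6-methylheptan-2-yl]-4,8-dimethylspiro[4.5]dec-7-ene | CC(C)(C)[Si](C)(C)OC[C@@H](C)CCC[C@@H](C)[C@H]1CC[C@H](C)[C@@]12CC=C(C)[C@@H](O[Si](C)(C)C(C)(C)C)C2 | intermediate
28 | (2S,6R)-6-[(1R,4S,5S,9S)-9-hydroxy-4,8-dimethylspiro[4.5]dec-7-en-1-yl]-2-methylheptan-1-ol | OC[C@@H](C)CCC[C@@H](C)[C@H]1CC[C@H](C)[C@@]12CC=C(C)[C@@H](O)C2 | intermediate
29 | (2S,6R)-6-[(1R,4S,5S,9S)-9-hydroxy-4,8-dimethylspiro[4.5]dec-7-en-1-yl]-2-methylheptyl acetate | CC(=O)OC[C@@H](C)CCC[C@@H](C)[C@H]1CC[C@H](C)[C@@]12CC=C(C)[C@@H](O)C2 | target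

**Step count**

Total step count: 22. Longest linear sequence: 19 steps (steps 4 to 22, from 1).

**Three steps most likely to fail**

**Step 14.**
- What may go wrong: the neopentyl surroundings of C1 may slow chelation and hydrogen transfer so far that incomplete epimerisation or substrate bias erodes control over C1 and C2. Traces of acid may also cost the silyl ether.
- The fallback gives up catalyst control and removes the C2 oxygen by way of the alkene. It sets out from 18.
- NaH and PhNTf2 in THF should give the enol triflate F1.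
- Pd(OAc)2, PPh3, HCO2H and Bu3N in DMF should reduce F1 to the cyclopentene ester F2.
- Mg in MeOH should saturate only the conjugated alkene. This gives 21 together with the C1 epimer F3.
- The two esters are separated, and F3 is re-equilibrated with NaOMe in MeOH and recycled.
- The route is rejoined at 21, so steps 14 to 16 are bypassed.

**Step 19.**
- What may go wrong: facial selectivity of the hydroboration at C1' may be poor, or transmetalation of the β-branched, crowded borane may be slow.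
- The fallback replaces substrate control with reagent control and changes the joining reaction. It sets out from 23.
- Horner–Wadsworth–Emmons olefination of 23 with 12 (NaH, THF, heat, with a check on the integrity of C1) should give the side-chain enoate F4.
- Copper hydride reduction as in step 10, but with (R)-p-Tol-BINAP, should set 1'R in the side-chain ester F5.
- LiAlH4 should give the primary alcohol F6.
- A Mitsunobu reaction with 1-phenyl-1H-tetrazole-5-thiol should give the tetrazolyl sulfide F7.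
- H2O2 with (NH4)6Mo7O24 should give the tetrazolyl sulfone F8.
- Julia–Kocienski olefination of F8 with aldehyde 4 (KN(SiMe3)2, THF, −78 °C) should form C3'=C4' and rejoin the route at 26.

**Step 13.**
- What may go wrong: the carbenoid may be diverted to the ring alkene or to the C4 methyl group, or the silyl ether on the same ring face may shield C5–H.
- The fallback redesigns the substrate rather than the catalyst. A small, electron-withdrawing acetate at C9 lowers the nucleophilicity of C7=C8 and clears the face of C5–H. It sets out from 16.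
- HF·pyridine should give the hydroxy keto ester F9.
- Ac2O in pyridine should give the acetoxy keto ester F10.
- Diazo transfer as in step 12 should give the acetoxy diazo keto ester F11.
- Rh2(OAc)4 should close the same C1–C5 bond to give the spiro acetate F12.
- K2CO3 in MeOH should free the spiro alcohol F13.
- TBSCl and imidazole bring the material back to 18.

**Further compounds**

F1 | step 14 | methyl (4S,5S,9S)-9-(TBS-oxy)-4,8-dimethyl-2-(trifluoromethylsulfonyloxy)spiro[4.5]deca-1,7-diene-1-carboxylate | COC(=O)C1=C(OS(=O)(=O)C(F)(F)F)C[C@H](C)[C@@]12CC=C(C)[C@@H](O[Si](C)(C)C(C)(C)C)C2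
F2 | step 14 | methyl (4S,5S,9S)-9-(TBS-oxy)-4,8-dimethylspiro[4.5]deca-1,7-diene-1-carboxylate | COC(=O)C1=CC[C@H](C)[C@@]12CC=C(C)[C@@H](O[Si](C)(C)C(C)(C)C)C2
F3 | step 14 | methyl (1R,4S,5S,9S)-9-(TBS-oxy)-4,8-dimethylspiro[4.5]dec-7-ene-1-carboxylate (C1 epimer of 21) | COC(=O)[C@@H]1CC[C@H](C)[C@@]12CC=C(C)[C@@H](O[Si](C)(C)C(C)(C)C)C2
F4 | step 19 | methyl (2E)-3-[(1R,4S,5S,9S)-9-(TBS-oxy)-4,8-dimethylspiro[4.5]dec-7-en-1-yl]but-2-enoate | COC(=O)/C=C(\C)[C@H]1CC[C@H](C)[C@@]12CC=C(C)[C@@H](O[Si](C)(C)C(C)(C)C)C2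
F5 | step 19 | methyl (3R)-3-[(1R,4S,5S,9S)-9-(TBS-oxy)-4,8-dimethylspiro[4.5]dec-7-en-1-yl]butanoate | COC(=O)C[C@@H](C)[C@H]1CC[C@H](C)[C@@]12CC=C(C)[C@@H](O[Si](C)(C)C(C)(C)C)C2
F6 | step 19 | (3R)-3-[(1R,4S,5S,9S)-9-(TBS-oxy)-4,8-dimethylspiro[4.5]dec-7-en-1-yl]butan-1-ol | OCC[C@@H](C)[C@H]1CC[C@H](C)[C@@]12CC=C(C)[C@@H](O[Si](C)(C)C(C)(C)C)C2
F7 | step 19 | 5-({(3R)-3-[(1R,4S,5S,9S)-9-(TBS-oxy)-4,8-dimethylspiro[4.5]dec-7-en-1-yl]butyl}sulfanyl)-1-phenyl-1H-tetrazole | c1ccc(cc1)-n1nnnc1SCC[C@@H](C)[C@H]2CC[C@H](C)[C@@]23CC=C(C)[C@@H](O[Si](C)(C)C(C)(C)C)C3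
F8 | step 19 | 5-({(3R)-3-[(1R,4S,5S,9S)-9-(TBS-oxy)-4,8-dimethylspiro[4.5]dec-7-en-1-yl]butyl}sulfonyl)-1-phenyl-1H-tetrazole | c1ccc(cc1)-n1nnnc1S(=O)(=O)CC[C@@H](C)[C@H]2CC[C@H](C)[C@@]23CC=C(C)[C@@H](O[Si](C)(C)C(C)(C)C)C3
F9 | step 13 | methyl (5S)-5-[(1R,5S)-5-hydroxy-4-methylcyclohex-3-en-1-yl]-3-oxohexanoate | COC(=O)CC(=O)C[C@H](C)[C@@H]1CC=C(C)[C@@H](O)C1
F10 | step 13 | methyl (5S)-5-[(1R,5S)-5-acetoxy-4-methylcyclohex-3-en-1-yl]-3-oxohexanoate | COC(=O)CC(=O)C[C@H](C)[C@@H]1CC=C(C)[C@@H](OC(C)=O)C1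
F11 | step 13 | methyl (5S)-5-[(1R,5S)-5-acetoxy-4-methylcyclohex-3-en-1-yl]-2-diazo-3-oxohexanoate | COC(=O)C(=[N+]=[N-])C(=O)C[C@H](C)[C@@H]1CC=C(C)[C@@H](OC(C)=O)C1
F12 | step 13 | methyl (1R,4S,5S,9S)-9-acetoxy-4,8-dimethyl-2-oxospiro[4.5]dec-7-ene-1-carboxylate | COC(=O)[C@H]1C(=O)C[C@H](C)[C@@]12CC=C(C)[C@@H](OC(C)=O)C2
F13 | step 13 | methyl (1R,4S,5S,9S)-9-hydroxy-4,8-dimethyl-2-oxospiro[4.5]dec-7-ene-1-carboxylate | COC(=O)[C@H]1C(=O)C[C@H](C)[C@@]12CC=C(C)[C@@H](O)C2
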